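**Retrosynthetic overview**
1. The strategy rests on the benzene ring of the benzofuran (C3a–C4–C5–C6–C7–C7a): oxygen on C4 and C7 (para), H on C5, aryl on C6. A carbene carbon (C4), a terminal alkyne (C5, C6) and one CO (C7) assemble this hydroquinone pattern on the furan C3a–C7a edge.
2. Late stage: target 19 ⇐ benzyl ether 18 (hydrogenolysis) ⇐ C7 phenol 17 (O-methylation).
3. Key disconnection: C4–C5, C6–C7 and C7–C7a of 17 ⇒ furan-3-yl methoxycarbene chromium complex 14 + 4-benzyloxyphenylacetylene 15 + one CO ligand.
4. 14 ⇐ acid chloride 10 + pentacarbonylchromate dianion; the furan acid ⇐ Johnson–Claisen rearrangement of hydroxy ester 3 (sets C3–CH3 and C2–CH2CO2Me) ⇐ diethyl furan-3,4-dicarboxylate 1.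
5. Ring order: the furan is bought, the benzene ring is the only ring made (step 8), and the phenyl ring arrives with 15.

Key step: step 8

Remark: the target has no stereocentre and its biaryl axis rotates freely, so the compound is achiral and no stereocontrol is needed. Sodium naphthalenide is taken as a separately prepared THF solution.

**Step 1**
Reactants: 1 diethyl furan-3,4-dicarboxylate
Product: 2 4-(ethoxycarbonyl)furan-3-carboxylic acid
Conditions: KOH (1.0 equiv), EtOH, 0 °C → rt; then 1 M HCl
Reagents that add atoms: potassium hydroxide, [K+].[OH-]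
Why: Monosaponification of a symmetrical vicinal diester, in which the carboxylate formed by the first hydrolysis shields the neighbouring ester electrostatically, so one equivalent of hydroxide should stop at the half-ester.

**Step 2**
Reactants: 2 4-(ethoxycarbonyl)furan-3-carboxylic acid
Product: 3 ethyl 4-(hydroxymethyl)furan-3-carboxylate
Conditions: BH3·THF (1.5 equiv), THF, 0 °C → rt; MeOH quench, aqueous work-up
Reagents that add atoms: none
Why: Chemoselective borane reduction, in which the carboxylic acid reacts through its acyloxyborane far faster than the ester, so only the acid should be reduced to the hydroxymethyl group.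

**Step 3**
Reactants: 3 ethyl 4-(hydroxymethyl)furan-3-carboxylate; 4 trimethyl orthoacetate
Product: 7 methyl 2-[4-(ethoxycarbonyl)-3-methylfuran-2-yl]acetate, via ketene acetal 5 (not isolated), via methylidene-dihydrofuran 6 (not isolated)
Conditions: MeC(OMe)3 (6 equiv), EtCO2H (0.1 equiv), xylene, sealed tube, 150 °C
Reagents that add atoms: none
Why: Johnson–Claisen rearrangement of a 3-furylmethanol, in which ketene acetal 5 undergoes a [3,3] shift across the furan C4=C5 bond onto the free α-carbon and the exocyclic methylene 6 tautomerises back to the furan, so one operation should place both the ring methyl and the CH2CO2Me group.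

**Step 4**
Reactants: 7 methyl 2-[4-(ethoxycarbonyl)-3-methylfuran-2-yl]acetate
Product: 8 5-(carboxymethyl)-4-methylfuran-3-carboxylic acid
Conditions: LiOH·H2O (4 equiv), THF/MeOH/H2O, 45 °C; then 1 M HCl to pH 2
Reagents that add atoms: lithium hydroxide, [Li+].[OH-]
Why: The hindered furan ester cannot be cleaved selectively beside the aliphatic methyl ester, so both are saponified (ester hydrolysis) to a diacid whose two carboxyl groups can then be told apart by esterification rate.

**Step 5**
Reactants: 8 5-(carboxymethyl)-4-methylfuran-3-carboxylic acid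
Product: 9 5-(2-methoxy-2-oxoethyl)-4-methylfuran-3-carboxylic acid
Conditions: HCl (cat., 0.1 M in MeOH), MeOH, rt
Reagents that add atoms: methanol, CO
Why: Fischer esterification under mild acid catalysis is much faster for the non-conjugated CH2CO2H group than for the furan-conjugated carboxyl group flanked by the C4 methyl, so the aliphatic monoester should form chemoselectively.

**Step 6**
Reactants: 9 5-(2-methoxy-2-oxoethyl)-4-methylfuran-3-carboxylic acid
Product: 10 methyl 2-[4-(chlorocarbonyl)-3-methylfuran-2-yl]acetate
Conditions: (COCl)2 (1.3 equiv), DMF (cat.), CH2Cl2, 0 °C → rt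
Reagents that add atoms: oxalyl chloride, O=C(Cl)C(=O)Cl
Why: Acid chloride formation through the catalytic chloroiminium (Vilsmeier-type) species runs cold and neutral, conditions that the methyl ester and the acceptor-substituted furan should tolerate.

**Step 7**
Reactants: 10 methyl 2-[4-(chlorocarbonyl)-3-methylfuran-2-yl]acetate; 11 chromium hexacarbonyl
Product: 14 pentacarbonyl{methoxy[5-(2-methoxy-2-oxoethyl)-4-methylfuran-3-yl]methylidene}chromium, via disodium pentacarbonylchromate 12 (not isolated), via sodium acylchromate 13 (not isolated)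
Conditions: Cr(CO)6, NaC10H8 (2.0 equiv), THF, –78 → 0 °C; then 10, –78 °C; then Me3OBF4, CH2Cl2, 0 °C
Reagents that add atoms: trimethyloxonium tetrafluoroborate, C[O+](C)C.F[B-](F)(F)F
Why: Acid chloride route to Fischer carbene complexes, in which dianion 12 is acylated at –78 °C at the acid chloride (by far the most electrophilic site, and an acylation that outruns α-deprotonation even with enolisable acid chlorides) and acylchromate 13 is O-methylated by the hard oxonium salt, whereas an organolithium route would not tolerate the ester.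

**Step 8**
Reactants: 14 pentacarbonyl{methoxy[5-(2-methoxy-2-oxoethyl)-4-methylfuran-3-yl]methylidene}chromium; 15 1-(benzyloxy)-4-ethynylbenzene
Product: 17 methyl 2-[6-(4-benzyloxyphenyl)-7-hydroxy-4-methoxy-3-methyl-1-benzofuran-2-yl]acetate, via tricarbonylchromium phenol complex 16 (not isolated)
Conditions: 15 (1.5 equiv), THF (0.05 M), 50 °C, Ar; then air, daylight, Et2O, rt
Reagents that add atoms: none
Why: Thermal loss of a cis CO ligand from 14 opens a site for the alkyne, which inserts into the Cr=C bond (C4–C5) to give an η3-vinylcarbene, and migratory insertion of a CO ligand then gives the chromium-bound η4-vinylketene (C6–C7). The benzene ring closes by 6π-electrocyclisation of this dienylketene onto the free furan α-carbon (C7–C7a), and tautomerisation of the cyclohexadienone gives the phenol as its tricarbonylchromium complex 16, from which air and light should release 17. This is the Dötz benzannulation, established for aryl and furyl methoxycarbene chromium complexes with terminal arylacetylenes. No stereocentre is formed. Two selectivities are needed: the regiochemistry of alkyne insertion, secured because a terminal alkyne turns its larger aryl end away from the carbene substituents and so next to the CO-derived carbon C7, leaving H on C5; and the site of closure, secured because the carbene carbon sits on a furan β-carbon whose one neighbour carries the methyl group and whose other neighbour is the only free α-CH. The carbene methoxy group becomes the C4 methoxy group, the CO ligand becomes C7–OH, and the CH2CO2Me group takes no part.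

**Step 9**
Reactants: 17 methyl 2-[6-(4-benzyloxyphenyl)-7-hydroxy-4-methoxy-3-methyl-1-benzofuran-2-yl]acetate
Product: 18 methyl 2-[6-(4-benzyloxyphenyl)-4,7-dimethoxy-3-methyl-1-benzofuran-2-yl]acetate
Conditions: MeI, K2CO3, acetone, 50 °C
Reagents that add atoms: iodomethane, CI
Why: Williamson O-methylation of the phenoxide with a carbonate base too weak to deprotonate the CH2CO2Me group, so the C7 methyl ether should form without C-alkylation.

**Step 10**
Reactants: 18 methyl 2-[6-(4-benzyloxyphenyl)-4,7-dimethoxy-3-methyl-1-benzofuran-2-yl]acetate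
Product: 19 phenylcandilide B, methyl 2-[6-(4-hydroxyphenyl)-4,7-dimethoxy-3-methyl-1-benzofuran-2-yl]acetate
Conditions: H2 (1 atm), 10% Pd/C, EtOAc/MeOH, rt
Reagents that add atoms: none
Why: Catalytic hydrogenolysis of the aryl benzyl ether at 1 atm and room temperature, under which the tetrasubstituted benzofuran C2=C3 bond, the methyl ethers and the ester should not be reduced.

**Compound list**
1 | diethyl furan-3,4-dicarboxylate | CCOC(=O)c1cocc1C(=O)OCC | starting material
2 | 4-(ethoxycarbonyl)furan-3-carboxylic acid | CCOC(=O)c1cocc1C(=O)O | intermediate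
3 | ethyl 4-(hydroxymethyl)furan-3-carboxylate | CCOC(=O)c1cocc1CO | intermediate
4 | trimethyl orthoacetate | COC(C)(OC)OC | starting material
5 | ethyl 4-{[(1-methoxyethenyl)oxy]methyl}furan-3-carboxylate (ketene acetal) | CCOC(=O)c1cocc1COC(=C)OC | intermediate (not isolated)
6 | ethyl 5-(2-methoxy-2-oxoethyl)-4-methylidene-4,5-dihydrofuran-3-carboxylate (racemic) | CCOC(=O)C1=COC(CC(=O)OC)C1=C | intermediate (not isolated)
7 | methyl 2-[4-(ethoxycarbonyl)-3-methylfuran-2-yl]acetate | CCOC(=O)c1coc(CC(=O)OC)c1C | intermediate
8 | 5-(carboxymethyl)-4-methylfuran-3-carboxylic acid | OC(=O)Cc1occ(C(=O)O)c1C | intermediate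
9 | 5-(2-methoxy-2-oxoethyl)-4-methylfuran-3-carboxylic acid | COC(=O)Cc1occ(C(=O)O)c1C | intermediate
10 | methyl 2-[4-(chlorocarbonyl)-3-methylfuran-2-yl]acetate | COC(=O)Cc1occ(C(=O)Cl)c1C | intermediate
11 | chromium hexacarbonyl | O=C=[Cr](=C=O)(=C=O)(=C=O)(=C=O)=C=O | starting material
12 | disodium pentacarbonylchromate(2–) | [Na+].[Na+].O=C=[Cr-2](=C=O)(=C=O)(=C=O)=C=O | intermediate (not isolated)
13 | sodium pentacarbonyl{[5-(2-methoxy-2-oxoethyl)-4-methylfuran-3-yl]carbonyl}chromate(1–), drawn as the oxidocarbene form | [Na+].[O-]C(=[Cr](=C=O)(=C=O)(=C=O)(=C=O)=C=O)c1coc(CC(=O)OC)c1C | intermediate (not isolated)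
14 | pentacarbonyl{methoxy[5-(2-methoxy-2-oxoethyl)-4-methylfuran-3-yl]methylidene}chromium | COC(=[Cr](=C=O)(=C=O)(=C=O)(=C=O)=C=O)c1coc(CC(=O)OC)c1C | intermediate
15 | 1-(benzyloxy)-4-ethynylbenzene | C#Cc1ccc(OCc2ccccc2)cc1 | starting material
16 | tricarbonyl(η6-arene)chromium complex of 17, Cr on the new benzene ring C3a–C7a (η6 bonding written as two dot-separated parts) | COC(=O)Cc1oc2c(O)c(-c3ccc(OCc4ccccc4)cc3)cc(OC)c2c1C.O=C=[Cr](=C=O)=C=O | intermediate (not isolated)
17 | methyl 2-[6-(4-benzyloxyphenyl)-7-hydroxy-4-methoxy-3-methyl-1-benzofuran-2-yl]acetate | COC(=O)Cc1oc2c(O)c(-c3ccc(OCc4ccccc4)cc3)cc(OC)c2c1C | intermediate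
18 | methyl 2-[6-(4-benzyloxyphenyl)-4,7-dimethoxy-3-methyl-1-benzofuran-2-yl]acetate | COC(=O)Cc1oc2c(OC)c(-c3ccc(OCc4ccccc4)cc3)cc(OC)c2c1C | intermediate
19 | phenylcandilide B, methyl 2-[6-(4-hydroxyphenyl)-4,7-dimethoxy-3-methyl-1-benzofuran-2-yl]acetate | COC(=O)Cc1oc2c(OC)c(-c3ccc(O)cc3)cc(OC)c2c1C | target

**Total step count:** 10. **Longest linear sequence:** 10 steps (1 → 19; 4, 11 and 15 are bought).

**Steps most likely to fail**

Step 8. After alkyne insertion the vinylcarbene may cyclise without taking up CO or take up a second alkyne. The electron-rich 7-hydroxy compound may also stay partly bound to chromium or be over-oxidised while it is released in air, so the material is spread over several species. Fallback (isolation at the quinone oxidation level instead of the phenol): setting out from 14, heated with 15 as in step 8, the crude mixture would not be aired but oxidised at once with ceric ammonium nitrate in MeCN/H2O at 0 °C. This strips chromium and should funnel the phenol, its complex and partly oxidised material into methyl 2-[6-(4-benzyloxyphenyl)-3-methyl-4,7-dioxo-4,7-dihydro-1-benzofuran-2-yl]acetate F1. Reduction with aqueous Na2S2O4 in EtOAc should give the hydroquinone methyl 2-[6-(4-benzyloxyphenyl)-4,7-dihydroxy-3-methyl-1-benzofuran-2-yl]acetate F2. Double O-methylation (Me2SO4, K2CO3, acetone, under argon) would come back to the route at 18, step 9 being skipped.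

Step 7. The strongly basic and reducing dianion may deprotonate the CH2CO2Me group or attack the ester in competition with acylation, so little acylchromate may form. Fallback (the ester is taken out of the molecule before chromium is brought in, and restored at the end): setting out from 9, its lithium salt would be reduced with LiBH4 in THF to 5-(2-hydroxyethyl)-4-methylfuran-3-carboxylic acid F3. TBSCl/imidazole in DMF should give tert-butyldimethylsilyl 5-[2-(tert-butyldimethylsilyloxy)ethyl]-4-methylfuran-3-carboxylate F4. Its silyl ester would be converted directly by (COCl)2/cat. DMF under neutral conditions into 5-[2-(tert-butyldimethylsilyloxy)ethyl]-4-methylfuran-3-carbonyl chloride F5, which has no acidic C–H and no second electrophile. Acylation of 12 and methylation as in step 7 should lead through the sodium acylchromate F6 to pentacarbonyl{[5-(2-tert-butyldimethylsilyloxyethyl)-4-methylfuran-3-yl](methoxy)methylidene}chromium F7. Benzannulation with 15 as in step 8 should give, through the tricarbonylchromium phenol complex F8, 6-(4-benzyloxyphenyl)-2-[2-(tert-butyldimethylsilyloxy)ethyl]-4-methoxy-3-methyl-1-benzofuran-7-ol F9. MeI/K2CO3 should give 6-(4-benzyloxyphenyl)-2-[2-(tert-butyldimethylsilyloxy)ethyl]-4,7-dimethoxy-3-methyl-1-benzofuran F10, and TBAF in THF 2-[6-(4-benzyloxyphenyl)-4,7-dimethoxy-3-methyl-1-benzofuran-2-yl]ethanol F11. TEMPO (cat.)/PhI(OAc)2 in MeCN/H2O should oxidise this through the unisolated aldehyde 2-[6-(4-benzyloxyphenyl)-4,7-dimethoxy-3-methyl-1-benzofuran-2-yl]acetaldehyde F12 to 2-[6-(4-benzyloxyphenyl)-4,7-dimethoxy-3-methyl-1-benzofuran-2-yl]acetic acid F13. TMSCHN2 in MeOH/toluene would come back to the route at 18.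

Step 3. The [3,3] shift has to break the aromaticity of an acceptor-substituted furan. It may be too slow at temperatures where the ketene acetal and the exocyclic-methylene intermediate decompose or oligomerise. Fallback (side chain brought in by cross-coupling instead of rearrangement): setting out from 3, SOCl2 in CH2Cl2 should give ethyl 4-(chloromethyl)furan-3-carboxylate F14, and zinc dust in acetic acid should reduce it to ethyl 4-methylfuran-3-carboxylate F15. NBS in DMF should brominate the α-position next to the methyl group, the other α-position being deactivated by the adjacent ester, to give ethyl 5-bromo-4-methylfuran-3-carboxylate F16. Pd-catalysed Negishi-type coupling (Pd2(dba)3, XPhos, THF) with the Reformatsky reagent (2-methoxy-2-oxoethyl)zinc bromide F17, made from methyl bromoacetate and zinc, would come back to the route at 7.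

**Further compounds**
F1 | step 8 | methyl 2-[6-(4-benzyloxyphenyl)-3-methyl-4,7-dioxo-4,7-dihydro-1-benzofuran-2-yl]acetate | COC(=O)Cc1oc2c(c1C)C(=O)C=C(c1ccc(OCc3ccccc3)cc1)C2=O
F2 | step 8 | methyl 2-[6-(4-benzyloxyphenyl)-4,7-dihydroxy-3-methyl-1-benzofuran-2-yl]acetate | COC(=O)Cc1oc2c(O)c(-c3ccc(OCc4ccccc4)cc3)cc(O)c2c1C
F3 | step 7 | 5-(2-hydroxyethyl)-4-methylfuran-3-carboxylic acid | OCCc1occ(C(=O)O)c1C
F4 | step 7 | tert-butyldimethylsilyl 5-[2-(tert-butyldimethylsilyloxy)ethyl]-4-methylfuran-3-carboxylate | CC(C)(C)[Si](C)(C)OCCc1occ(C(=O)O[Si](C)(C)C(C)(C)C)c1C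
F5 | step 7 | 5-[2-(tert-butyldimethylsilyloxy)ethyl]-4-methylfuran-3-carbonyl chloride | CC(C)(C)[Si](C)(C)OCCc1occ(C(=O)Cl)c1C
F6 | step 7 | sodium pentacarbonyl{[5-(2-tert-butyldimethylsilyloxyethyl)-4-methylfuran-3-yl]carbonyl}chromate(1–) | [Na+].[O-]C(=[Cr](=C=O)(=C=O)(=C=O)(=C=O)=C=O)c1coc(CCO[Si](C)(C)C(C)(C)C)c1C
F7 | step 7 | pentacarbonyl{[5-(2-tert-butyldimethylsilyloxyethyl)-4-methylfuran-3-yl](methoxy)methylidene}chromium | COC(=[Cr](=C=O)(=C=O)(=C=O)(=C=O)=C=O)c1coc(CCO[Si](C)(C)C(C)(C)C)c1C
F8 | step 7 | tricarbonyl(η6-arene)chromium complex of F9 (η6 bonding written as two dot-separated parts) | CC(C)(C)[Si](C)(C)OCCc1oc2c(O)c(-c3ccc(OCc4ccccc4)cc3)cc(OC)c2c1C.O=C=[Cr](=C=O)=C=O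
F9 | step 7 | 6-(4-benzyloxyphenyl)-2-[2-(tert-butyldimethylsilyloxy)ethyl]-4-methoxy-3-methyl-1-benzofuran-7-ol | CC(C)(C)[Si](C)(C)OCCc1oc2c(O)c(-c3ccc(OCc4ccccc4)cc3)cc(OC)c2c1C
F10 | step 7 | 6-(4-benzyloxyphenyl)-2-[2-(tert-butyldimethylsilyloxy)ethyl]-4,7-dimethoxy-3-methyl-1-benzofuran | CC(C)(C)[Si](C)(C)OCCc1oc2c(OC)c(-c3ccc(OCc4ccccc4)cc3)cc(OC)c2c1C
F11 | step 7 | 2-[6-(4-benzyloxyphenyl)-4,7-dimethoxy-3-methyl-1-benzofuran-2-yl]ethanol | OCCc1oc2c(OC)c(-c3ccc(OCc4ccccc4)cc3)cc(OC)c2c1C
F12 | step 7 | 2-[6-(4-benzyloxyphenyl)-4,7-dimethoxy-3-methyl-1-benzofuran-2-yl]acetaldehyde | O=CCc1oc2c(OC)c(-c3ccc(OCc4ccccc4)cc3)cc(OC)c2c1C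
F13 | step 7 | 2-[6-(4-benzyloxyphenyl)-4,7-dimethoxy-3-methyl-1-benzofuran-2-yl]acetic acid | OC(=O)Cc1oc2c(OC)c(-c3ccc(OCc4ccccc4)cc3)cc(OC)c2c1C
F14 | step 3 | ethyl 4-(chloromethyl)furan-3-carboxylate | CCOC(=O)c1cocc1CCl
F15 | step 3 | ethyl 4-methylfuran-3-carboxylate | CCOC(=O)c1cocc1C
F16 | step 3 | ethyl 5-bromo-4-methylfuran-3-carboxylate | CCOC(=O)c1coc(Br)c1C
F17 | step 3 | (2-methoxy-2-oxoethyl)zinc bromide | COC(=O)C[Zn]Br
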